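The route rests on disconnecting all three C–Br bonds of ring B (C2', C4', C5') at once, with a nitrogen atom standing in for the hydrogen at C3'. That carbon lies para to the C6' hydroxyl and between the C2' and C4' bromines, exactly where bromine would otherwise enter first. A single bromination of acetanilide 8, a diaryl ether whose ring A already carries both bromines ortho and para to its hydroxyl, fills every open position of ring B; hydrolysis and reductive deamination then expose C3'–H. Compound 8 comes from an SNAr coupling, Baeyer–Villiger oxidation, demethylation and one-flask nitro reduction/acetylation.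

Key step: step 5

Remark: the target has no stereocentre and its diaryl ether axis rotates freely, so it is one achiral compound and no step has to set configuration. Ring B carries primed locants (C1' ether carbon, C6' hydroxyl carbon); ring A carries unprimed ones (C1 hydroxyl carbon, C6 ether carbon).

Step 1
Reactants: 1 2-methoxy-5-nitrophenol; 2 2,4-dibromo-6-fluorobenzaldehyde
Product: 3 2,4-dibromo-6-(2-methoxy-5-nitrophenoxy)benzaldehyde
Conditions: K2CO3, DMF, 80 °C
Reagents that add atoms: none
Why: SNAr by addition–elimination, in which the phenoxide of 1 attacks the fluorine-bearing carbon ortho to the formyl group (Meisenheimer adduct stabilised by the aldehyde) and fluoride leaves far faster than either bromide, so both C–Br bonds should survive.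

Step 2
Reactants: 3 2,4-dibromo-6-(2-methoxy-5-nitrophenoxy)benzaldehyde
Product: 5 2,4-dibromo-6-(2-methoxy-5-nitrophenoxy)phenol, via aryl formate 4 (not isolated)
Conditions: mCPBA, CH2Cl2, 0 → 40 °C; aq. Na2SO3 wash; then MeOH, cat. HCl, rt
Reagents that add atoms: mCPBA, OOC(=O)c1cccc(Cl)c1
Why: Baeyer–Villiger (Dakin-type) oxidation, in which the aryl group of the Criegee adduct, assisted by the lone pair of the ortho aryloxy oxygen, should migrate in preference to hydride to give formate 4, which acid-catalysed methanolysis cleaves, while the nitro group keeps ring B inert to the peracid.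

Step 3
Reactants: 5 2,4-dibromo-6-(2-methoxy-5-nitrophenoxy)phenol
Product: 6 2,4-dibromo-6-(2-hydroxy-5-nitrophenoxy)phenol
Conditions: BBr3, CH2Cl2, −78 °C → rt; H2O quench
Reagents that add atoms: none
Why: Lewis acid ether cleavage, in which BBr3 binds the methoxy oxygen and bromide removes the methyl group by SN2 as bromomethane, whereas the diaryl ether offers no sp3 carbon to attack and the nitro and bromo groups are inert.

Step 4
Reactants: 6 2,4-dibromo-6-(2-hydroxy-5-nitrophenoxy)phenol
Product: 8 N-[3-(3,5-dibromo-2-hydroxyphenoxy)-4-hydroxyphenyl]acetamide, via aminophenol 7 (not isolated)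
Conditions: Fe powder, AcOH, 60 °C; then Ac2O (1.2 equiv), rt
Reagents that add atoms: acetic anhydride, CC(=O)OC(C)=O
Why: Béchamp reduction of the nitro group by iron in acetic acid leaves aryl bromides untouched, and the oxidation-prone para-aminophenol 7 is acetylated in the same flask, where the amine should outcompete both uncatalysed phenols for the anhydride (chemoselective N-acylation of an aminophenol).

Step 5
Reactants: 8 N-[3-(3,5-dibromo-2-hydroxyphenoxy)-4-hydroxyphenyl]acetamide
Product: 9 N-[2,5,6-tribromo-3-(3,5-dibromo-2-hydroxyphenoxy)-4-hydroxyphenyl]acetamide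
Conditions: Br2 (3.1 equiv), AcOH, 15 → 45 °C; aq. NaHSO3 quench
Reagents that add atoms: bromine, BrBr
Why: Three successive electrophilic aromatic substitutions (Wheland intermediate, then loss of a proton) take place on ring B, the closest known reaction type being the exhaustive bromination of anilides and phenols that underlies the tribromoaniline-to-tribromobenzene sequence. C5' is activated by the ortho C6' hydroxyl, C4' by the ortho acetamido group together with the para ether oxygen, and C2' by the ortho acetamido group together with the ortho ether oxygen, so each open site of ring B has a strong donor. C3', the site para to the C6' hydroxyl that would otherwise brominate first, is occupied by nitrogen and cannot react. No ring is closed and no stereocentre is formed; the selectivity needed is ring B over ring A. Ring A's two open positions, C3 and C5, are para and ortho to the bridging oxygen and so are not inert, but they are meta to the ring A hydroxyl, flanked by bromine and served only by that shared aryloxy donor, which together with a limit of about three equivalents of bromine at mild temperature should hold ring A at two bromines. The N-acetyl group tempers the para-aminophenol so that bromine substitutes instead of oxidising it to a quinone imine, and the bisulfite quench should return any such imine to the phenol.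

Step 6
Reactants: 9 N-[2,5,6-tribromo-3-(3,5-dibromo-2-hydroxyphenoxy)-4-hydroxyphenyl]acetamide
Product: 12 2,3,5-tribromo-6-(3,5-dibromo-2-hydroxyphenoxy)phenol, via aminophenol 10 (not isolated), via diazonium hydrogensulfate 11 (not isolated)
Conditions: H2SO4/AcOH/H2O, 110 °C, N2; then NaNO2, 0 °C; then 50% aq. H3PO2, 0 °C → rt
Reagents that add atoms: none
Why: Acid-catalysed amide hydrolysis frees the twisted, doubly ortho-brominated aniline 10 in a medium that the aryl bromides, phenols and diaryl ether tolerate, nitrosylsulfuric acid formed on adding nitrite diazotises this weak base in the same flask, and hypophosphorous acid then reduces diazonium ion 11 by the radical-chain hydrodediazoniation used to take 2,4,6-tribromoaniline to 1,3,5-tribromobenzene, the strong acid keeping the para-hydroxy diazonium ion protonated instead of letting it settle as a sluggish quinone diazide.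

Compound list
1 | 2-methoxy-5-nitrophenol | COc1ccc(cc1O)[N+](=O)[O-] | starting material
2 | 2,4-dibromo-6-fluorobenzaldehyde | O=Cc1c(F)cc(Br)cc1Br | starting material
3 | 2,4-dibromo-6-(2-methoxy-5-nitrophenoxy)benzaldehyde | COc1ccc(cc1Oc1cc(Br)cc(Br)c1C=O)[N+](=O)[O-] | intermediate
4 | 2,4-dibromo-6-(2-methoxy-5-nitrophenoxy)phenyl formate | COc1ccc(cc1Oc1cc(Br)cc(Br)c1OC=O)[N+](=O)[O-] | intermediate
5 | 2,4-dibromo-6-(2-methoxy-5-nitrophenoxy)phenol | COc1ccc(cc1Oc1cc(Br)cc(Br)c1O)[N+](=O)[O-] | intermediate
6 | 2,4-dibromo-6-(2-hydroxy-5-nitrophenoxy)phenol | Oc1ccc(cc1Oc1cc(Br)cc(Br)c1O)[N+](=O)[O-] | intermediate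
7 | 4-amino-2-(3,5-dibromo-2-hydroxyphenoxy)phenol | Nc1ccc(O)c(Oc2cc(Br)cc(Br)c2O)c1 | intermediate
8 | N-[3-(3,5-dibromo-2-hydroxyphenoxy)-4-hydroxyphenyl]acetamide | CC(=O)Nc1ccc(O)c(Oc2cc(Br)cc(Br)c2O)c1 | intermediate
9 | N-[2,5,6-tribromo-3-(3,5-dibromo-2-hydroxyphenoxy)-4-hydroxyphenyl]acetamide | CC(=O)Nc1c(Br)c(Br)c(O)c(Oc2cc(Br)cc(Br)c2O)c1Br | intermediate
10 | 4-amino-2,3,5-tribromo-6-(3,5-dibromo-2-hydroxyphenoxy)phenol | Nc1c(Br)c(Br)c(O)c(Oc2cc(Br)cc(Br)c2O)c1Br | intermediate
11 | 2,3,6-tribromo-5-(3,5-dibromo-2-hydroxyphenoxy)-4-hydroxybenzenediazonium hydrogensulfate | N#[N+]c1c(Br)c(Br)c(O)c(Oc2cc(Br)cc(Br)c2O)c1Br.OS(=O)(=O)[O-] | intermediate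
12 | 2,3,5-tribromo-6-(3,5-dibromo-2-hydroxyphenoxy)phenol | Oc1c(Br)cc(Br)cc1Oc1c(Br)cc(Br)c(Br)c1O | target

Total step count: 6. Longest linear sequence: 6 steps (1 and 2 to 12).

Steps most likely to fail

Step 5. The third substitution, at the crowded C2' position between the ether oxygen and the amide, may stall. Forcing it could then brominate ring A ortho to the bridging oxygen or oxidise the acetamidophenol to a quinone imine. The fallback sets out from 5 and lets a free amino group drive the two difficult substitutions while a methyl ether masks the para oxygen. Iron in acetic acid would reduce 5 to 2-(5-amino-2-methoxyphenoxy)-4,6-dibromophenol F1. Two equivalents of bromine in acetic acid at 0 °C should then brominate both positions ortho to the amine, giving 2-(3-amino-2,4-dibromo-6-methoxyphenoxy)-4,6-dibromophenol F2. BBr3 would unmask the phenol to give 4-amino-3,5-dibromo-2-(3,5-dibromo-2-hydroxyphenoxy)phenol F3. One equivalent of bromine in AcOH/48% HBr, with a bisulfite quench, should then fill the last position ortho to the new hydroxyl; if the aminophenol is oxidised in passing, bromide addition to the quinone imine should lead to the same product. The fallback returns to the route at 10, which is diazotised and reduced as in the later stages of step 6.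

Step 2. Hydride instead of aryl migration in the Criegee adduct of the electron-poor, doubly ortho-substituted aldehyde would deliver the benzoic acid, or the oxidation may simply be slow. The fallback sets out from 1 and carries no bromine through the oxidation. SNAr of 1 on commercial 2-fluorobenzaldehyde F4 (K2CO3, DMAc, 130 °C) would give 2-(2-methoxy-5-nitrophenoxy)benzaldehyde F5. mCPBA oxidation of this more electron-rich aldehyde should give 2-(2-methoxy-5-nitrophenoxy)phenyl formate F6, and methanolysis then 2-(2-methoxy-5-nitrophenoxy)phenol F7. Two equivalents of bromine in acetic acid should brominate ortho and para to the ring A hydroxyl, the nitro-deactivated ring B staying untouched. The fallback returns to the route at 5.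

Step 6. Hydrolysis of the hindered anilide may be slow, the liberated aminophenol may oxidise, or the para-hydroxy diazonium ion may settle as a quinone diazide that resists reduction. The fallback sets out from 9 and masks both phenols first. Methyl iodide and K2CO3 in acetone would give N-[2,5,6-tribromo-3-(3,5-dibromo-2-methoxyphenoxy)-4-methoxyphenyl]acetamide F8. Acid hydrolysis would give the isolable, oxidation-stable 2,5,6-tribromo-3-(3,5-dibromo-2-methoxyphenoxy)-4-methoxyaniline F9. Diazotisation in H2SO4/AcOH would give 2,5,6-tribromo-3-(3,5-dibromo-2-methoxyphenoxy)-4-methoxybenzenediazonium hydrogensulfate F10, which hypophosphorous acid should reduce to 1,2,5-tribromo-4-(3,5-dibromo-2-methoxyphenoxy)-3-methoxybenzene F11. BBr3 would cleave both methyl ethers, and the fallback returns to the route at 12.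

Further compounds
F1 | step 5 | 2-(5-amino-2-methoxyphenoxy)-4,6-dibromophenol | COc1ccc(N)cc1Oc1cc(Br)cc(Br)c1O
F2 | step 5 | 2-(3-amino-2,4-dibromo-6-methoxyphenoxy)-4,6-dibromophenol | COc1cc(Br)c(N)c(Br)c1Oc1cc(Br)cc(Br)c1O
F3 | step 5 | 4-amino-3,5-dibromo-2-(3,5-dibromo-2-hydroxyphenoxy)phenol | Nc1c(Br)cc(O)c(Oc2cc(Br)cc(Br)c2O)c1Br
F4 | step 2 | 2-fluorobenzaldehyde (purchased) | O=Cc1ccccc1F
F5 | step 2 | 2-(2-methoxy-5-nitrophenoxy)benzaldehyde | COc1ccc(cc1Oc1ccccc1C=O)[N+](=O)[O-]
F6 | step 2 | 2-(2-methoxy-5-nitrophenoxy)phenyl formate | COc1ccc(cc1Oc1ccccc1OC=O)[N+](=O)[O-]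
F7 | step 2 | 2-(2-methoxy-5-nitrophenoxy)phenol | COc1ccc(cc1Oc1ccccc1O)[N+](=O)[O-]
F8 | step 6 | N-[2,5,6-tribromo-3-(3,5-dibromo-2-methoxyphenoxy)-4-methoxyphenyl]acetamide | CC(=O)Nc1c(Br)c(Br)c(OC)c(Oc2cc(Br)cc(Br)c2OC)c1Br
F9 | step 6 | 2,5,6-tribromo-3-(3,5-dibromo-2-methoxyphenoxy)-4-methoxyaniline | Nc1c(Br)c(Br)c(OC)c(Oc2cc(Br)cc(Br)c2OC)c1Br
F10 | step 6 | 2,5,6-tribromo-3-(3,5-dibromo-2-methoxyphenoxy)-4-methoxybenzenediazonium hydrogensulfate | N#[N+]c1c(Br)c(Br)c(OC)c(Oc2cc(Br)cc(Br)c2OC)c1Br.OS(=O)(=O)[O-]
F11 | step 6 | 1,2,5-tribromo-4-(3,5-dibromo-2-methoxyphenoxy)-3-methoxybenzene | COc1c(Br)cc(Br)cc1Oc1c(Br)cc(Br)c(Br)c1OC
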